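## The problem

Target 17 is a cis-fused bicycle in which a 1,2-dioxane (O1, O2, C3, C4, C5, C6) and a γ-lactone (C1, C2, C3, C4, O4) share the C3–C4 bond, and C6 carries a methyl group and an unbranched 10-phenyldecyl chain (numbering used throughout: C1 lactone carbonyl, C2 its CH2, C3 the peroxy CH, C4 the methyl-bearing lactone carbinol carbon, C5 the ring CH2, C6 the methyl-bearing peroxy carbon, C7 the first chain carbon; O1 on C3 and O2 on C6 are the peroxide oxygens, O4 is the lactone ring oxygen). Of the three stereocentres, C4 and C6 are fully substituted, oxygen-bearing carbons separated by the C5 methylene, and C3 is the only CH. C3 can be governed by C4, because the lactone demands that the C2 arm and O4 be cis, but C4 and C6 cannot govern each other across a CH2 in an open chain, so C4 needs an enantioselective reaction of its own. C6 is the hardest centre: a tertiary peroxide carbon whose two carbon substituents other than the ring CH2 (methyl and chain CH2) differ little, which radical oxygenation makes without facial bias and which the one stereospecific method, opening of an epoxide by H2O2, makes only at the cost of an extra hydroxyl on the neighbouring carbon. The O–O bond will not survive reducing agents, organometallic reagents or low-valent metals, the C3–H next to O1 invites base-induced Kornblum–DeLaMare cleavage and the β-peroxy lactone invites E1cB opening, so all C–C bonds should be made before the peroxide and the endgame should be acidic. The feature that makes the key step possible is that C3 carries O1, one hydrogen and the CH2–C1(=O) arm, which is what the ketone carbon of a β-keto ester becomes when the hydroperoxide on C6, four atoms away, closes on it to a six-membered peroxy-hemiketal and the hemiketal hydroxyl is replaced by hydride; O4 must be masked meanwhile, or the keto ester would close to a tetronic acid.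

## Retrosynthesis

**Lactone C1–O4.** Target 17 is opened at the lactone C–O bond to the cis hydroxy ester 16 and further to its O4 triethylsilyl ether 15. Cutting here, and not at O1–C3 of the intact lactone, keeps the endgame acidic and avoids a base-mediated peroxide conjugate addition next to the sensitive C3–H. Compound 15 is monocyclic and carries all three stereocentres. The forward step asks only that the C2 arm and O4 be cis on the dioxane.

**O1–C3 and C3–H (key step).** Dioxane 15 is traced to peroxy-hemiketal 14 and this to the open δ-hydroperoxy β-keto ester 13. Compared with cutting O2–C6, this cut uses the carbon that is naturally electrophilic, a ketone, and gives an acyclic precursor with two stereocentres. The forward reaction must close the ring, ionise the hemiketal and deliver hydride to the face of C3 trans to O4, without touching the silyl ether or the tertiary C6–O bond.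

**C6–O2.** Hydroperoxide 13 comes from silyl peroxide 12, and 12 from alkene 11 by Markovnikov addition of H and OO–Si across the double bond at C6. This is preferred to epoxide perhydrolysis because it leaves no extra hydroxyl and lets the whole chain be present. Its cost is that the C6 radical is trapped from both faces, so the material is expected to run as a mixture of C6 epimers through 12 and 13 and to be resolved only at the rigid dioxane 15. Isomers of 11 with the double bond toward C7 give the same radical and need not be separated.

**C2–C3.** Keto ester 11 is cut to α-silyloxy ester 10 and the enolate of methyl acetate, used as a reagent (crossed Claisen condensation). This is chosen over homologation from an aldehyde because C3 arrives at the ketone oxidation level in one step and C4, having no hydrogen, cannot epimerise. The forward step asks for acylation of a hindered ester.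

**C4–C5.** Ester 10 is the silyl ether of ene adduct 9, which is cut to ethyl pyruvate 8 and alkene 7 (enantioselective carbonyl-ene reaction). The neighbouring cuts, C3–C4 or C4–CH3, would require enantioselective additions to unactivated or poorly differentiated ketones. Here the chelating 1,2-dicarbonyl is the ideal substrate for a chiral Lewis acid, and the cut removes the only catalyst-controlled stereocentre together with half the skeleton.

**The chain.** Alkene 7 is cut at C7–C8 to methallyl chloride 5 and Grignard reagent 6, made from bromide 4. Bromide 4 is cut at the benzylic bond to 1,9-dibromononane 2 and phenylmagnesium bromide 3, made from bromobenzene 1. Both are copper-catalysed Grignard couplings carried out before any sensitive group exists.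

## Roads not taken

Alternative 1: The cut joins C1 and C6 as the double bond of a six-membered carbocycle, the cis hydroxy mesylate A2, which would come from m-xylene A1 by Birch reduction, desymmetrising syn-dihydroxylation and mesylation. In the forward key step, O3 followed by Me2S cleaves C1=C6 and the C4 hydroxyl closes on the new C1 aldehyde to give lactol A3, with C6 as a methyl ketone side chain.
- Merits: the C3/C4 relationship comes from a syn-dihydroxylation on a ring, and C3 would finally be set by stereospecific inversion when a C6 hydroperoxide displaces the mesylate. That is more secure than a conformational argument.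
- Weak points: C6 is left as a methyl ketone, so the chain and the peroxide must both be installed there by olefination and radical oxygenation, or by organometallic addition and ionising perhydrolysis, and neither controls C6. The displacement is at a secondary carbon next to a quaternary one and competes with β-elimination of the mesylate once the lactol is oxidised to the lactone. The desymmetrisation must tell apart two enantiotopic faces of a trisubstituted alkene, and extra redox steps are needed.
- Comparison: this road is better on C3 and no better on C6. The chosen plan sets against it a shorter sequence, a C4 centre from a catalytic reaction on an ideal substrate, and a chain that is present from the start.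

Alternative 2: The cut is C4–C5 together with the lactone C1–O4. In the forward key step a monovalent copper alkoxide (CuOt-Bu) with a chiral bisphosphine adds the chain-bearing 2-substituted allylboronate A5 to the ketone of methyl levulinate A4, and the tertiary alkoxide closes on the ester to give lactone A6.
- Merits: the full carbon skeleton and the lactone arise in one catalytic asymmetric step. After dehydrogenation of A6 at C2–C3, C3 would be set by conjugate addition of a C6 hydroperoxide, where cis fusion is the only outcome.
- Weak points: the ketone of A4 offers the catalyst only a methyl group against an unbranched CH2 chain, the difficult case for enantioselective ketone allylation. A5 needs its own synthesis. The dehydrogenation of A6 must be done in the presence of the alkene. C6 is again made by uncontrolled radical oxygenation.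
- Comparison: this road is safer at C3. The chosen plan is safer at C4 and reaches C3 at the right oxidation level directly from the Claisen step. Both pay the same price at C6.

Alternative 3: The cut is O2–C6 and O1–C3 in one operation, with the chain cut back to a single carbon. In the forward key step H2O2 with catalytic H3PMo12O40 opens the epoxy butenolide A7 at tertiary C6 with inversion, and Et2NH then triggers 6-exo conjugate addition of the hydroperoxide to the butenolide, giving the C7 alcohol bicycle A8.
- Merits: this is the only road that controls C6, because the epoxide configuration is transferred stereospecifically. C3 is fixed by the cis fusion.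
- Weak points: perhydrolysis leaves a hydroxyl on C7, so the ten-carbon chain must be attached after the peroxide and lactone exist (oxidation, olefination, diimide reduction) under conditions that threaten the C3–H and the O–O bond. A7 needs two separate asymmetric operations.
- Comparison: on C6 this road is clearly better, and it should be preferred if material throughput at C6 matters more than step count. The chosen plan sets against it nine steps from commodity chemicals, all C–C bonds made before the peroxide, and no ylide or strong base after it, and it accepts the loss of the C6 epimer.

Key step: step 8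

Assumption: [Cu((S,S)-t-Bu-box)](SbF6)2 is taken to direct addition to the si face of chelated pyruvate, as in its aldol reactions, so the (R,R) complex is specified for (R)-9; if the sense proves opposite, only the ligand enantiomer changes.

Remark: the cobalt oxygenation is not expected to discriminate the faces of C6, so from step 6 to step 8 each numbered structure denotes the (6R) compound, which is carried together with its (6S) epimer until the chromatographic separation at the dioxane stage after step 8; the same holds for the silyl peroxides F4 and F5 of the fallbacks.

## Route

Step 1
Reactants: 1 bromobenzene; 2 1,9-dibromononane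
Product: 4 (9-bromononyl)benzene, via phenylmagnesium bromide 3 (not isolated)
Conditions: Mg, THF, reflux; then 2 (3 equiv), Li2CuCl4 (3 mol %), THF, 0 °C to rt
Reagents that add atoms: none
Why: Grignard formation followed by Kochi-type copper-catalysed coupling of the aryl Grignard reagent with a primary alkyl bromide; the excess of 2 should keep double arylation low and is recovered by distillation.

Step 2
Reactants: 4 (9-bromononyl)benzene; 5 3-chloro-2-methylprop-1-ene
Product: 7 2-methyl-12-phenyldodec-1-ene, via (9-phenylnonyl)magnesium bromide 6 (not isolated)
Conditions: Mg, THF, 40 °C; then 5 (1.5 equiv), CuI (5 mol %), THF, −20 °C to rt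
Reagents that add atoms: none
Why: Copper-catalysed allylic substitution of methallyl chloride by a primary alkyl Grignard reagent; the allyl unit is symmetric, so SN2 and SN2' attack give the same 1,1-disubstituted alkene.

Step 3
Reactants: 7 2-methyl-12-phenyldodec-1-ene; 8 ethyl pyruvate
Product: 9 ethyl (2R)-2-hydroxy-2-methyl-4-methylidene-14-phenyltetradecanoate
Conditions: 8 (3 equiv), [Cu((R,R)-t-Bu-box)](SbF6)2 (10 mol %; t-Bu-box = 2,2'-(propane-2,2-diyl)bis(4-tert-butyl-4,5-dihydro-1,3-oxazole)), CH2Cl2, 40 °C, sealed vessel
Reagents that add atoms: none
Why: Enantioselective carbonyl-ene reaction: pyruvate chelates the divalent copper centre through both carbonyl oxygens, the tert-butyl groups of the (R,R) ligand leave the re face of the ketone open, and the alkene adds there with transfer of an allylic hydrogen, setting C4 as R. Hydrogen transfer from C7 instead of the methyl group would give double-bond isomers with the same C4 centre, which converge in step 6.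

Step 4
Reactants: 9 ethyl (2R)-2-hydroxy-2-methyl-4-methylidene-14-phenyltetradecanoate
Product: 10 ethyl (2R)-2-methyl-4-methylidene-14-phenyl-2-(triethylsilyloxy)tetradecanoate
Conditions: Et3SiOTf (1.5 equiv), 2,6-lutidine (2.5 equiv), CH2Cl2, 0 °C to rt
Reagents that add atoms: triethylsilyl trifluoromethanesulfonate, CC[Si](CC)(CC)OS(=O)(=O)C(F)(F)F
Why: Silylation of a hindered tertiary alcohol with a silyl triflate and a non-nucleophilic base; masking O4 prevents the keto ester of step 5 from closing to a tetronic acid.

Step 5
Reactants: 10 ethyl (2R)-2-methyl-4-methylidene-14-phenyl-2-(triethylsilyloxy)tetradecanoate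
Product: 11 methyl (4R)-4-methyl-6-methylidene-3-oxo-16-phenyl-4-(triethylsilyloxy)hexadecanoate
Conditions: LiN(i-Pr)2 (3.6 equiv), MeOAc (3.5 equiv), THF, −78 °C; then 10, −78 to −40 °C; aq. NH4Cl
Reagents that add atoms: methyl acetate (as its lithium enolate), COC(C)=O
Why: Crossed Claisen condensation: the acetate enolate adds to the ethyl ester, ethoxide leaves, and the product is shielded from a second addition as its enolate, which is why excess enolate is used. C4 has no hydrogen and cannot epimerise.

Step 6
Reactants: 11 methyl (4R)-4-methyl-6-methylidene-3-oxo-16-phenyl-4-(triethylsilyloxy)hexadecanoate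
Product: 12 methyl (4R,6R)-4,6-dimethyl-3-oxo-16-phenyl-4-(triethylsilyloxy)-6-(triethylsilylperoxy)hexadecanoate
Conditions: Co(thd)2 (10 mol %; thd = 2,2,6,6-tetramethylheptane-3,5-dionate), O2 (1 atm), Et3SiH (2.5 equiv), ClCH2CH2Cl, rt
Reagents that add atoms: dioxygen, O=O; triethylsilane, CC[SiH](CC)CC
Why: Mukaiyama–Isayama hydroperoxysilylation: a cobalt hydride gives H to the less substituted alkene carbon, the tertiary C6 radical takes up O2 and the peroxyl radical is silylated; alkene isomers with the double bond toward C7 give the same radical. Capture of O2 by the planar radical is not expected to distinguish faces, so 12 should be obtained as a near-equal mixture with its C6 epimer, and the mixture is carried on unseparated.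

Step 7
Reactants: 12 methyl (4R,6R)-4,6-dimethyl-3-oxo-16-phenyl-4-(triethylsilyloxy)-6-(triethylsilylperoxy)hexadecanoate (carried with its C6 epimer)
Product: 13 methyl (4R,6R)-6-hydroperoxy-4,6-dimethyl-3-oxo-16-phenyl-4-(triethylsilyloxy)hexadecanoate
Conditions: AcOH–THF–H2O (3:1:1), 0 °C to rt
Reagents that add atoms: none
Why: Acidic hydrolysis of the silyl peroxide, whose Si–OO bond is far more labile than the hindered tertiary silyl ether. The free hydroperoxide is expected to begin adding to the C3 ketone already here, so the material is used as obtained and the C6 epimers are still not separated.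

Step 8
Reactants: 13 methyl (4R,6R)-6-hydroperoxy-4,6-dimethyl-3-oxo-16-phenyl-4-(triethylsilyloxy)hexadecanoate (carried with its C6 epimer)
Product: 15 methyl 2-[(3R,4R,6R)-4,6-dimethyl-6-(10-phenyldecyl)-4-(triethylsilyloxy)-1,2-dioxan-3-yl]acetate, via peroxy-hemiketal 14 (not isolated)
Conditions: Et3SiH (4 equiv), Me3SiOTf (1.5 equiv), CH2Cl2, −78 to −40 °C; then aq. NaHCO3; chromatography
Reagents that add atoms: none
Why: The C6 hydroperoxide adds to the C3 ketone in a 6-exo-trig closure that forms O1–C3 and the 1,2-dioxane ring as peroxy-hemiketal 14, the cyclic form being favoured by the two fully substituted carbons in the tether. Me3SiOTf silylates and ionises the hemiketal oxygen to a cyclic peroxycarbenium ion and Et3SiH transfers hydride to C3 (ionic hydrogenation); the closest known reaction type is the silane and Lewis acid reduction of 3-alkoxy- and 3-hydroxy-1,2-dioxanes and 1,2-dioxolanes through such cations. C3 is the only new stereocentre and is controlled by the ring: the half-chair with the C6 chain and the C4 methyl group equatorial has only a methyl/oxygen syn-axial contact, whereas the other has a methyl/alkyl one, so the C4–OSiEt3 bond should sit pseudoaxial. Hydride should enter on the axial trajectory that leads directly to a chair, anti to that C–O bond (the polar Felkin–Anh arrangement), so that H ends trans and the CH2CO2Me arm cis to O4, which is the (3R) configuration. The selectivity the step needs is this facial one at C3, and it rests on the configurations of C4 and C6 and on the bulky silyl ether, not on the reagent. At low temperature the tertiary silyl ether, the ester and the tertiary C6–O bond should stay intact. The (6S) material carried from step 6 runs through the same sequence to C6-epimeric dioxanes, and these, with any (3S) isomer, are removed from 15 by chromatography at this first rigid, non-tautomeric stage.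

Step 9
Reactants: 15 methyl 2-[(3R,4R,6R)-4,6-dimethyl-6-(10-phenyldecyl)-4-(triethylsilyloxy)-1,2-dioxan-3-yl]acetate
Product: 17 (3R,4aR,7aR)-3,4a-dimethyl-3-(10-phenyldecyl)tetrahydrofuro[3,2-c][1,2]dioxin-6(3H)-one, via hydroxy ester 16 (not isolated)
Conditions: 48 % aq. HF, MeCN, 0 °C to rt; then TsOH·H2O (cat.), CH2Cl2, rt
Reagents that add atoms: none
Why: HF cleaves the tertiary silyl ether without touching the O–O bond, and the freed O4 hydroxyl, cis to the ester arm, closes by acid-catalysed lactonisation (5-exo-trig) to the cis-fused γ-lactone. No stereocentre is touched and no base is present that could open the β-peroxy lactone.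

## Compound list

1 | bromobenzene | Brc1ccccc1 | starting material
2 | 1,9-dibromononane | BrCCCCCCCCCBr | starting material
3 | phenylmagnesium bromide | Br[Mg]c1ccccc1 | intermediate (not isolated)
4 | (9-bromononyl)benzene | BrCCCCCCCCCc1ccccc1 | intermediate
5 | 3-chloro-2-methylprop-1-ene | C=C(C)CCl | starting material
6 | (9-phenylnonyl)magnesium bromide | Br[Mg]CCCCCCCCCc1ccccc1 | intermediate (not isolated)
7 | 2-methyl-12-phenyldodec-1-ene | C=C(C)CCCCCCCCCCc1ccccc1 | intermediate
8 | ethyl pyruvate | CCOC(=O)C(C)=O | starting material
9 | ethyl (2R)-2-hydroxy-2-methyl-4-methylidene-14-phenyltetradecanoate | C=C(CCCCCCCCCCc1ccccc1)C[C@@](C)(O)C(=O)OCC | intermediate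
10 | ethyl (2R)-2-methyl-4-methylidene-14-phenyl-2-(triethylsilyloxy)tetradecanoate | C=C(CCCCCCCCCCc1ccccc1)C[C@@](C)(O[Si](CC)(CC)CC)C(=O)OCC | intermediate
11 | methyl (4R)-4-methyl-6-methylidene-3-oxo-16-phenyl-4-(triethylsilyloxy)hexadecanoate | C=C(CCCCCCCCCCc1ccccc1)C[C@@](C)(O[Si](CC)(CC)CC)C(=O)CC(=O)OC | intermediate
12 | methyl (4R,6R)-4,6-dimethyl-3-oxo-16-phenyl-4-(triethylsilyloxy)-6-(triethylsilylperoxy)hexadecanoate | C[C@@](OO[Si](CC)(CC)CC)(CCCCCCCCCCc1ccccc1)C[C@@](C)(O[Si](CC)(CC)CC)C(=O)CC(=O)OC | intermediate
13 | methyl (4R,6R)-6-hydroperoxy-4,6-dimethyl-3-oxo-16-phenyl-4-(triethylsilyloxy)hexadecanoate | C[C@@](OO)(CCCCCCCCCCc1ccccc1)C[C@@](C)(O[Si](CC)(CC)CC)C(=O)CC(=O)OC | intermediate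
14 | methyl 2-[(4R,6R)-3-hydroxy-4,6-dimethyl-6-(10-phenyldecyl)-4-(triethylsilyloxy)-1,2-dioxan-3-yl]acetate (both C3 anomers) | C[C@@]1(CCCCCCCCCCc2ccccc2)C[C@@](C)(O[Si](CC)(CC)CC)C(O)(CC(=O)OC)OO1 | intermediate (not isolated)
15 | methyl 2-[(3R,4R,6R)-4,6-dimethyl-6-(10-phenyldecyl)-4-(triethylsilyloxy)-1,2-dioxan-3-yl]acetate | C[C@@]1(CCCCCCCCCCc2ccccc2)C[C@@](C)(O[Si](CC)(CC)CC)[C@@H](CC(=O)OC)OO1 | intermediate
16 | methyl 2-[(3R,4R,6R)-4-hydroxy-4,6-dimethyl-6-(10-phenyldecyl)-1,2-dioxan-3-yl]acetate | C[C@@]1(CCCCCCCCCCc2ccccc2)C[C@@](C)(O)[C@@H](CC(=O)OC)OO1 | intermediate (not isolated)
17 | (3R,4aR,7aR)-3,4a-dimethyl-3-(10-phenyldecyl)tetrahydrofuro[3,2-c][1,2]dioxin-6(3H)-one | C[C@@]1(CCCCCCCCCCc2ccccc2)C[C@@]2(C)OC(=O)C[C@H]2OO1 | target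

## Step count and least certain steps

Total step count: 9. Longest linear sequence: 9 steps (1 → 4 → 7 → 9 → 10 → 11 → 12 → 13 → 15 → 17).

**Step 8 (key step).** The most likely failure is poor facial selectivity at C3. The steric preference that puts the C4–O bond pseudoaxial is opposed by the tendency of oxocarbenium-type ions to place the better donor, here the C4–CH3 bond, pseudoaxial next to the cationic carbon, and attack on that half-chair would put the arm trans to O4. A second failure is slow ionisation, because the cation is flanked by the ester-bearing CH2 and a C–O bond, with loss of a C2 proton to an exocyclic enol peroxide instead of reduction.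

The fallback forms O1–C3 by conjugate addition, where cis fusion is enforced; it sets out from 11 and returns at 17. NaBH4 in MeOH at 0 °C would reduce the C3 ketone to the hydroxy ester F1 (both C3 epimers). Aqueous HF in MeCN would then remove the silyl ether, and the γ-hydroxy ester would close to the hydroxy lactone F2. MsCl and Et3N would eliminate to the butenolide F3. The cobalt conditions of step 6, selective for the electron-rich 1,1-disubstituted alkene, would give the silyl peroxide F4, again with its C6 epimer. Et2NH in CF3CH2OH would free the hydroperoxide, which adds 6-exo to the butenolide to give 17, separated from its C6 epimer by chromatography.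

**Step 6.** Lack of facial discrimination at the C6 radical is expected and budgeted: about half of the material should run through the (6S) series and be discarded after step 8. Stereospecific control would require the epoxide perhydrolysis of the route through A8, with its late chain attachment, and is not adopted. What may additionally go wrong is sequestration of cobalt by the chelating β-keto ester, or oxygenation at C2, which would stall the hydrogen-atom transfer.

The fallback runs the oxygenation at the alcohol oxidation level; it sets out from 11 and returns at 12. NaBH4 would give the hydroxy ester F1, the same cobalt conditions would give the hydroxy silyl peroxide F5, and Dess–Martin periodinane, which tolerates peroxides, would restore the C3 ketone to give 12.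

**Step 5.** The ester carbonyl of 10 is attached to a fully substituted, silyloxy-bearing carbon. Slow acylation, with self-condensation of the acetate enolate on warming, is the likely failure.

The fallback replaces the acylation by an aldol addition and an oxidation; it sets out from 10 and returns at 11. i-Bu2AlH at −78 °C would give the aldehyde F6, the lithium enolate of methyl acetate would add at −78 °C to give the hydroxy ester F1, and Dess–Martin periodinane would give 11.

**Step 3.** A pyruvate ester is a weaker enophile than a glyoxylate, and the long-chain alkene may react slowly or with lower enantioselectivity than simple 1,1-disubstituted alkenes. Erosion of enantiomeric purity at C4 cannot be corrected later.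

The fallback sets C4 by auxiliary control instead; it sets out from Grignard reagent 6 and returns at 9. Reagent 6 would be coupled (CuI) with excess 3-chloro-2-(chloromethyl)prop-1-ene to give the allylic chloride F7. The lithium enolate of (2S,5S)-2-tert-butyl-5-methyl-1,3-dioxolan-4-one, made from (S)-lactic acid and pivalaldehyde, would be alkylated with F7 (NaI, THF, −78 °C) anti to the tert-butyl group to give the dioxolanone F8, and acid-catalysed ethanolysis of F8 would give 9.

## Further compounds

F1 | step 8 | methyl (4R)-3-hydroxy-4-methyl-6-methylidene-16-phenyl-4-(triethylsilyloxy)hexadecanoate (both C3 epimers) | C=C(CCCCCCCCCCc1ccccc1)C[C@@](C)(O[Si](CC)(CC)CC)C(O)CC(=O)OC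
F2 | step 8 | (5R)-4-hydroxy-5-methyl-5-(2-methylidene-12-phenyldodecyl)oxolan-2-one (both C4 epimers) | C=C(CCCCCCCCCCc1ccccc1)C[C@@]1(C)OC(=O)CC1O
F3 | step 8 | (5R)-5-methyl-5-(2-methylidene-12-phenyldodecyl)furan-2(5H)-one | C=C(CCCCCCCCCCc1ccccc1)C[C@@]1(C)OC(=O)C=C1
F4 | step 8 | (5R)-5-methyl-5-[(2R)-2-methyl-12-phenyl-2-(triethylsilylperoxy)dodecyl]furan-2(5H)-one | C[C@@](OO[Si](CC)(CC)CC)(CCCCCCCCCCc1ccccc1)C[C@@]1(C)OC(=O)C=C1
F5 | step 6 | methyl (4R,6R)-3-hydroxy-4,6-dimethyl-16-phenyl-4-(triethylsilyloxy)-6-(triethylsilylperoxy)hexadecanoate (both C3 epimers) | C[C@@](OO[Si](CC)(CC)CC)(CCCCCCCCCCc1ccccc1)C[C@@](C)(O[Si](CC)(CC)CC)C(O)CC(=O)OC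
F6 | step 5 | (2R)-2-methyl-4-methylidene-14-phenyl-2-(triethylsilyloxy)tetradecanal | C=C(CCCCCCCCCCc1ccccc1)C[C@@](C)(O[Si](CC)(CC)CC)C=O
F7 | step 3 | 2-(chloromethyl)-12-phenyldodec-1-ene | C=C(CCl)CCCCCCCCCCc1ccccc1
F8 | step 3 | (2S,5R)-2-tert-butyl-5-methyl-5-(2-methylidene-12-phenyldodecyl)-1,3-dioxolan-4-one | C=C(CCCCCCCCCCc1ccccc1)C[C@@]1(C)O[C@H](C(C)(C)C)OC1=O
A1 | alternative 1 | 1,3-dimethylbenzene (m-xylene) | Cc1cccc(C)c1
A2 | alternative 1 | (1S,6R)-6-hydroxy-4,6-dimethylcyclohex-3-en-1-yl methanesulfonate | CC1=CC[C@H](OS(C)(=O)=O)[C@](C)(O)C1
A3 | alternative 1 | (2R,3S)-5-hydroxy-2-methyl-2-(2-oxopropyl)oxolan-3-yl methanesulfonate | CC(=O)C[C@@]1(C)OC(O)C[C@@H]1OS(C)(=O)=O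
A4 | alternative 2 | methyl 4-oxopentanoate (methyl levulinate) | COC(=O)CCC(C)=O
A5 | alternative 2 | 4,4,5,5-tetramethyl-2-(2-methylidene-12-phenyldodecyl)-1,3,2-dioxaborolane | C=C(CCCCCCCCCCc1ccccc1)CB1OC(C)(C)C(C)(C)O1
A6 | alternative 2 | (S)-5-methyl-5-(2-methylidene-12-phenyldodecyl)oxolan-2-one | C=C(CCCCCCCCCCc1ccccc1)C[C@@]1(C)OC(=O)CC1
A7 | alternative 3 | (5R)-5-methyl-5-{[(2R)-2-methyloxiran-2-yl]methyl}furan-2(5H)-one | C[C@]1(CO1)C[C@@]2(C)OC(=O)C=C2
A8 | alternative 3 | (3S,4aR,7aR)-3-(hydroxymethyl)-3,4a-dimethyltetrahydrofuro[3,2-c][1,2]dioxin-6(3H)-one | C[C@@]1(CO)C[C@@]2(C)OC(=O)C[C@H]2OO1
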